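**Assumptions (one line each)**
- Diarylheptanoid numbering is used for the chain: C1/C2 = CH2CH2Ar, C3 = carbinol, C4 = CH2, C5=C6 = alkene, C7 = diaryl methine. The target SMILES is then (3S,5E,7R).
- The facial sense of the new step 5 cannot be assigned from precedent. (R)-TRIP is written; if the first run gives the 7S epimer (calyxin B), (S)-TRIP is used with nothing else changed.

**Retrosynthetic overview**
1. Last bond, C7–C3′: catalyst-controlled dehydrative Friedel–Crafts union of the unprotected chalcone helichrysetin with a vinyl para-quinone methide (p-QM) generated in situ from a C7 carbinol; this sets C7.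
2. The C7 carbinol (3S, C7 deliberately racemic and erased in step 5) comes from E-selective cross-metathesis of a (S)-homoallylic alcohol with rac-1-(4-hydroxyphenyl)allyl alcohol.
3. The (S)-homoallylic alcohol (C3, first stereocentre) comes from chiral phosphoric acid-catalysed allylboration of 3-(4-hydroxyphenyl)propanal.
4. Helichrysetin comes from Claisen–Schmidt condensation of two achiral phenols.
5. No ring is formed; all four benzene rings are purchased and no protecting groups are used.

**Route**

Step 1
Reactants: 1 3-(4-hydroxyphenyl)propanal; 2 allylboronic acid pinacol ester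
Product: 3 (S)-1-(4-hydroxyphenyl)hex-5-en-3-ol
Conditions: 2 (1.3 equiv), (R)-TRIP (5 mol%), 4 Å MS, toluene/CH2Cl2 4:1, −30 °C, 24 h; aq. NaHCO3 work-up
Reagents that add atoms: allylboronic acid pinacol ester (compound 2), C=CCB1OC(C)(C)C(C)(C)O1
Why: Chiral phosphoric acid-catalysed aldehyde allylboration (Antilla type) through a chair transition state; (R)-TRIP delivers allyl to the Re face as it does for benzaldehyde, which here is 3S because allyl outranks CH2CH2Ar, with about 85–90% ee expected for a β-arylpropanal and the minor enantiomer removed after step 5 as a diastereomer.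

Step 2
Reactants: 4 4-hydroxybenzaldehyde; 5 vinylmagnesium bromide
Product: 6 rac-1-(4-hydroxyphenyl)prop-2-en-1-ol
Conditions: 5 (3.0 equiv, 1 M in THF), THF, 0 °C to rt, 3 h; cold sat. NH4Cl quench, used promptly
Reagents that add atoms: vinylmagnesium bromide (compound 5), C=C[Mg]Br
Why: Grignard 1,2-addition to the aldehyde, with the first equivalent consumed by the phenol; the carbinol is left racemic on purpose because it is ionised away in step 5.

Step 3
Reactants: 3 (S)-1-(4-hydroxyphenyl)hex-5-en-3-ol; 6 rac-1-(4-hydroxyphenyl)prop-2-en-1-ol
Product: 7 (3S,5E,7RS)-1,7-bis(4-hydroxyphenyl)hept-5-ene-3,7-diol (1:1 at C7)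
Conditions: 6 (2.0 equiv), Hoveyda–Grubbs II (5 mol%), 1,4-benzoquinone (10 mol%), degassed EtOAc, 40 °C, 12 h; Et3N-deactivated silica
Reagents that add atoms: none
Why: Olefin cross-metathesis of a type I homoallylic alcohol with a type II secondary allylic alcohol is E-selective and tolerates free phenols and alcohols; benzoquinone suppresses Ru–H isomerisation of the aryl vinyl carbinol, and C3 is untouched.

Step 4
Reactants: 8 2′,4′-dihydroxy-6′-methoxyacetophenone; 4 4-hydroxybenzaldehyde
Product: 9 helichrysetin, (E)-1-(2,4-dihydroxy-6-methoxyphenyl)-3-(4-hydroxyphenyl)prop-2-en-1-one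
Conditions: 4 (1.2 equiv), 60% aq. KOH (20 equiv), EtOH, rt, 72 h; ice/2 M HCl to pH 4, recrystallise
Reagents that add atoms: none
Why: Claisen–Schmidt aldol condensation; E1cB dehydration gives only the E-enone, and the chelated 2′-OH/6′-OMe pattern keeps the product as the open chalcone on mild acidification.

Step 5
Reactants: 7 (3S,5E,7RS)-1,7-bis(4-hydroxyphenyl)hept-5-ene-3,7-diol; 9 helichrysetin
Product: 10 epicalyxin B, (E)-1-{2,4-dihydroxy-3-[(1R,2E,5S)-5-hydroxy-1,7-bis(4-hydroxyphenyl)hept-2-en-1-yl]-6-methoxyphenyl}-3-(4-hydroxyphenyl)prop-2-en-1-one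
Conditions: 9 (2.0 equiv), (R)-TRIP (10 mol%), 3 Å MS, CHCl3/EtOAc 3:1, 0 °C, 7 added over 6 h by syringe pump; reverse-phase prep-HPLC, excess 9 recovered
Reagents that add atoms: none
Why: Proposed new method: a chiral phosphoric acid-catalysed, stereoablative 1,6-Friedel–Crafts arylation in which both C7 epimers of 7 lose water to one planar δ-alkyl vinyl p-QM, the catalyst P–OH hydrogen-bonds the quinone methide carbonyl while P=O binds the chalcone 4′-OH, and the 3,3′-aryl walls deliver C3′ (the site flanked by two small OH groups) to one face of C7 (the methide carbon, nearest the catalyst bridge) rather than to C5, setting 7R under catalyst control with the remote C3 carbinol as a spectator; the closest known reaction type is phosphoric acid-catalysed 1,6-addition of naphthols and indoles to aryl p-QMs generated in situ from p-hydroxybenzyl alcohols, not yet shown for a vinyl p-QM with an acylphloroglucinol chalcone nucleophile or with an unprotected polyphenol partner.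

**Compound list**
1 | 3-(4-hydroxyphenyl)propanal | O=CCCc1ccc(O)cc1 | starting material
2 | allylboronic acid pinacol ester | C=CCB1OC(C)(C)C(C)(C)O1 | starting material
3 | (S)-1-(4-hydroxyphenyl)hex-5-en-3-ol | C=CC[C@@H](O)CCc1ccc(O)cc1 | intermediate
4 | 4-hydroxybenzaldehyde | O=Cc1ccc(O)cc1 | starting material
5 | vinylmagnesium bromide | C=C[Mg]Br | starting material
6 | rac-1-(4-hydroxyphenyl)prop-2-en-1-ol | C=CC(O)c1ccc(O)cc1 | intermediate
7 | (3S,5E,7RS)-1,7-bis(4-hydroxyphenyl)hept-5-ene-3,7-diol | OC(/C=C/C[C@@H](O)CCc1ccc(O)cc1)c1ccc(O)cc1 | intermediate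
8 | 2′,4′-dihydroxy-6′-methoxyacetophenone | COc1cc(O)cc(O)c1C(C)=O | starting material
9 | helichrysetin | COc1cc(O)cc(O)c1C(=O)/C=C/c1ccc(O)cc1 | intermediate
10 | epicalyxin B (3S,7R) | COc1cc(O)c([C@H](/C=C/C[C@@H](O)CCc2ccc(O)cc2)c2ccc(O)cc2)c(O)c1C(=O)/C=C/c1ccc(O)cc1 | target

**Totals**
- Total steps: 5
- Longest linear sequence: 3 (steps 1, 3, 5)

**Three steps most likely to fail**
1. Step 5 (proposed new step). Failure modes: attack at C5 giving the styrene regioisomer, attack from C5′ of the chalcone, tautomerisation of the p-QM to a dienyl phenol, or low facial control. Fallback with known chemistry: disconnect C6–C7 instead, using a chiral biphenol (3,3′-Br2-BINOL)-catalysed addition of an (E)-alkenyl boronate to an ortho-quinone methide. The boronate comes from phosphoric acid-catalysed propargylation of 1 with allenyl-B(pin) followed by alkyne hydroboration; the ortho-quinone methide comes from the A-ring ortho-hydroxybenzhydryl ethyl ether built on protected acetophenone 8. Claisen–Schmidt condensation with 4 and deprotection finish the route; the C7/C5 question disappears.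
2. Step 3 (cross-metathesis). Failure modes: Ru–H isomerisation of 6 to the propiophenone, or loss of the acid-sensitive p-hydroxybenzylic alcohol on purification. Fallback: alkyne route. Phosphoric acid-catalysed propargylation of 1 gives the (S)-homopropargylic alcohol; its lithium acetylide adds to 4-(TBSO)benzaldehyde; Red-Al trans-reduction of the propargylic alcohol gives the E-allylic alcohol; TBAF then gives 7.
3. Step 4 (unprotected Claisen–Schmidt). Failure modes: low conversion from the deactivated phenoxide aldehyde, or flavanone formation on work-up. Fallback: protecting-group route. MOM-protect 8 (4′-OH) and 4, condense with KOH/EtOH, and remove MOM with HCl/MeOH to give 9.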